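**Plan**
- Retrosynthesis: the C9 methacrylate, the C1–C2 oxirane oxygen and the C15 aldehyde oxygen come off first. C11=C13 and C7–C11 are then cut together, which opens the lactone ring to a C8 diethylphosphonoacetate next to a C6–C7 epoxide.
- Enabling feature: on the cyclohexane ring the C6 hydroxyl is trans to C11 on C7, while C11 is cis to the ring oxygen on C8 of the cis-fused five-membered lactone. This pattern results when a 6β,7β-epoxide is opened at C7 from the α face by a carbon attached through O8.
- Earlier cuts: C8–O (inversion), the C6/C7 and C8/C9 epoxide oxygens, C1=C2 (Wittig), C5–C4 (conjugate addition) and C10–CH3 (Birch alkylation), leading back to benzoic acid.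
- Forward order: carbocycle from benzoic acid, prochiral dienone, isopropenyl addition, oxygenation at C9/C8 and then C6/C7, lactone ring (key step), enal, oxirane, methacrylate.
- Stereochemistry: C5 and C10 come from the (S)-BINAP/rhodium desymmetrisation. C9 comes from enone epoxidation anti to the C10 methyl. C8 is set by two inversions, C6 by hydroxyl-directed epoxidation, C7 by backside epoxide opening, and C1 by O9-directed epoxidation.

Key step: step 17

Convention: elemane-type numbering is used. C10 is the quaternary carbon and C5 the carbon bearing the C3 side chain (C4, C3, C15), followed by C6, C7, C8, C9 round the ring. C1/C2 form the two-carbon arm on C10 and C11–C13 are the lactone carbons. β is the ring face carrying the C10 methyl, α the opposite face.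
Remark: the target is made as the open 6-hydroxy enal that is drawn; a possible ring–chain equilibrium with the O6–C15 lactol is not considered.

**Step 1**
Reactants: 1 benzoic acid
Product: 2 1-methylcyclohexa-2,5-diene-1-carboxylic acid
Conditions: Li, NH3(l), THF, −78 °C; MeI; aq. HCl work-up
Reagents that add atoms: methyl iodide CI
Why: Birch reductive alkylation: dissolving-metal reduction of the benzoate gives the ring dienolate, which methyl iodide alkylates at the carboxyl-bearing carbon, so the future quaternary C10 is built while still achiral.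

**Step 2**
Reactants: 2 1-methylcyclohexa-2,5-diene-1-carboxylic acid
Product: 3 (1-methylcyclohexa-2,5-dien-1-yl)methanol
Conditions: LiAlH4, THF, 0 °C to rt
Reagents that add atoms: none
Why: Hydride reduction of a carboxylic acid, to which the skipped diene is inert, should deliver the C1 carbinol.

**Step 3**
Reactants: 3 (1-methylcyclohexa-2,5-dien-1-yl)methanol
Product: 4 tert-butyl[(1-methylcyclohexa-2,5-dien-1-yl)methoxy]diphenylsilane
Conditions: TBDPSCl, imidazole, DMF, rt
Reagents that add atoms: tert-butyl(chloro)diphenylsilane CC(C)(C)[Si](Cl)(c1ccccc1)c1ccccc1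
Why: Routine silylation of a primary alcohol; the large silyl group makes the CH2O arm much bulkier than the methyl group, a difference that step 5 relies on.

**Step 4**
Reactants: 4 silyl ether of the dienyl carbinol
Product: 5 4-methyl-4-[(tert-butyldiphenylsilyloxy)methyl]cyclohexa-2,5-dien-1-one
Conditions: Rh2(cap)4 (1 mol %), t-BuOOH, K2CO3, CH2Cl2, rt
Reagents that add atoms: tert-butyl hydroperoxide CC(C)(C)OO
Why: Catalytic allylic oxidation with t-BuOOH: the doubly allylic ring CH2 is the only activated C–H site and should be taken to the ketone (future C7), giving the prochiral cross-conjugated dienone.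

**Step 5**
Reactants: 5 prochiral dienone; 6 isopropenylboronic acid pinacol ester
Product: 7 5β-isopropenyl-10β-methyl-10α-(TBDPS-oxymethyl)cyclohex-8-en-7-one (isopropenyl cis to methyl)
Conditions: [Rh(C2H4)2Cl]2 (2.5 mol %), (S)-BINAP (6 mol %), KOH, dioxane/H2O (10:1), 40 °C
Reagents that add atoms: isopropenylboronic acid pinacol ester (6) CC(=C)B1OC(C)(C)C(C)(C)O1
Why: Hayashi–Miyaura asymmetric conjugate addition used as a desymmetrisation: the (S)-BINAP–rhodium alkenyl species fixes C5 in the sense known for cyclohexenone, and only one of the two enantiotopic enone arms lets it enter anti to the CH2OTBDPS group, which sets C10 at the same time and leaves the mismatched second enone of 7 unreacted.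

**Step 6**
Reactants: 7 enone
Product: 8 8α,9α-epoxy-5β-isopropenyl-10β-methyl-10α-(TBDPS-oxymethyl)cyclohexan-7-one
Conditions: 30% H2O2, NaOH (cat.), MeOH, 0 °C
Reagents that add atoms: hydrogen peroxide OO
Why: Weitz–Scheffer nucleophilic epoxidation touches only the electron-poor C8=C9 bond, and hydroperoxide adds axially at C9 anti to the axial C10 methyl and trans to the C5 isopropenyl group (as with 1-en-3-one steroids and carvone), which sets the 9α C–O bond.

**Step 7**
Reactants: 8 epoxy ketone
Product: 9 8α,9α-epoxy-7α-ol (hydroxyl cis to the epoxide)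
Conditions: LiBH(s-Bu)3 (L-Selectride), THF, −78 °C
Reagents that add atoms: none
Why: Ketone reduction with a bulky borohydride: hydride should arrive from the β face, away from the epoxide oxygen and along the equatorial trajectory, giving the axial 7α-alcohol, a centre that step 8 erases.

**Step 8**
Reactants: 9 epoxy alcohol
Product: 10 8α,9α-epoxy-5β-isopropenyl-10β-methyl-10α-(TBDPS-oxymethyl)cyclohex-6-ene (vinyl epoxide)
Conditions: Ph2S[OC(CF3)2Ph]2 (Martin sulfurane), CH2Cl2, 0 °C to rt
Reagents that add atoms: none
Why: Sulfurane-mediated dehydration (E2): the axial C7 leaving group has a usable antiperiplanar hydrogen only at C6 because C8 is an epoxide carbon, so C6=C7 should form regiospecifically under neutral conditions that spare the new vinyl epoxide.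

**Step 9**
Reactants: 10 vinyl epoxide silyl ether
Product: 11 10α-hydroxymethyl vinyl epoxide
Conditions: Bu4NF, THF, 0 °C to rt
Reagents that add atoms: none
Why: Fluoride cleavage of the silyl ether runs under non-acidic conditions that the vinyl epoxide tolerates.

**Step 10**
Reactants: 11 primary alcohol
Product: 12 10α-formyl vinyl epoxide
Conditions: Pr4N[RuO4] (5 mol %), NMO, 4 Å MS, CH2Cl2, rt
Reagents that add atoms: none
Why: Ley–Griffith oxidation is neutral and catalytic, stops at the non-enolisable neopentyl aldehyde and leaves epoxide and alkenes untouched.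

**Step 11**
Reactants: 12 aldehyde
Product: 13 8α,9α-epoxy-5β-isopropenyl-10β-methyl-10α-vinylcyclohex-6-ene
Conditions: Ph3PCH3Br, KOt-Bu, THF, 0 °C
Reagents that add atoms: methyltriphenylphosphonium bromide C[P+](c1ccccc1)(c1ccccc1)c1ccccc1.[Br-]
Why: Wittig methylenation of the only carbonyl group, which has no α-hydrogen and cannot epimerise, installs C2.

**Step 12**
Reactants: 13 vinyl epoxide
Product: 14 8β-acetoxy-9α-hydroxy-5β-isopropenyl-10β-methyl-10α-vinylcyclohex-6-ene
Conditions: AcOH, NaOAc, CH2Cl2, 0 °C to rt
Reagents that add atoms: acetic acid CC(=O)O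
Why: Acidolysis of a vinyl epoxide: acetate attacks the allylic C8 from the β face with inversion in the trans-diaxial mode (C9 is neopentyl and not allylic), so O9 stays α and C8 receives the β-oxygen that will steer step 15.

**Step 13**
Reactants: 14 hydroxy acetate
Product: 15 8β-acetoxy-9α-triethylsilyloxy compound
Conditions: TESOTf, 2,6-lutidine, CH2Cl2, −78 to 0 °C
Reagents that add atoms: triethylsilyl triflate CC[Si](CC)(CC)OS(=O)(=O)C(F)(F)F
Why: Silyl triflate silylation is strong enough for the hindered C9 hydroxyl and installs a group that cannot participate at C8 in step 16.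

**Step 14**
Reactants: 15 acetate
Product: 16 8β-hydroxy-9α-triethylsilyloxy-5β-isopropenyl-10β-methyl-10α-vinylcyclohex-6-ene (allylic alcohol)
Conditions: i-Bu2AlH, CH2Cl2, −78 °C; aq. potassium sodium tartrate
Reagents that add atoms: none
Why: Reductive ester cleavage at low temperature frees the C8 allylic alcohol through an aluminium alkoxide, which avoids base-induced 1,2-silyl migration.

**Step 15**
Reactants: 16 allylic alcohol
Product: 17 6β,7β-epoxy-8β-ol (cis-epoxy alcohol) with 9α-OTES
Conditions: VO(acac)2 (5 mol %), t-BuOOH, CH2Cl2, 0 °C to rt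
Reagents that add atoms: tert-butyl hydroperoxide CC(C)(C)OO
Why: Hydroxyl-directed epoxidation of an allylic alcohol: the vanadium alkoxide on the pseudoaxial 8β-oxygen delivers oxygen only to the β face of C6=C7, which sets C6 and leaves the vinyl and isopropenyl groups, which have no allylic hydroxyl, untouched.

**Step 16**
Reactants: 17 cis-epoxy alcohol; 18 diethylphosphonoacetic acid
Product: 19 6β,7β-epoxy-9α-triethylsilyloxy-8α-yl diethylphosphonoacetate (ester anti to the epoxide oxygen)
Conditions: PPh3, DIAD, toluene, 0 °C to rt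
Reagents that add atoms: diethylphosphonoacetic acid (18) OC(=O)CP(=O)(OCC)OCC
Why: Mitsunobu esterification: the fairly acidic carboxylic acid displaces the C8 oxyphosphonium ion by SN2 from the α face, so C8 is inverted and the ester ends up anti to the epoxide and cis to O9, while the silyl ether cannot participate and no β-hydrogen is placed for elimination.

**Step 17**
Reactants: 19 epoxy phosphonoacetate; 20 formaldehyde (as paraformaldehyde)
Product: 22 6β-hydroxy-9α-triethylsilyloxy α-methylene-γ-lactone (C11 on C7 and O8 both α), via α-phosphono lactone 21 (not isolated)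
Conditions: NaH (1.05 equiv), THF (0.01 M), 0 to 60 °C; then (CH2O)n, 0 °C to rt
Reagents that add atoms: formaldehyde (20) C=O
Why: Proposed new method: NaH deprotonates the phosphonoacetate CH2 and the carbanion, held on O8 on the α face, attacks C7 anti to the β-epoxide oxygen, forming C7–C11 and the lactone ring and leaving the oxygen on C6 as an alkoxide; this alkoxide is quenched at once by the far more acidic C11–H of 21, which regenerates a phosphonate carbanion that olefinates formaldehyde (Horner–Wadsworth–Emmons) to C11=C13. The closest known reaction types are the intramolecular opening of epoxides by malonate-type ester carbanions to γ-lactones and the methylenation of α-phosphono-γ-lactones with formaldehyde; what is new is their union on an O-tethered phosphonoacetate in one flask. The five-membered lactone closes in the 5-exo-tet mode, and because the charge is carried by the exocyclic phosphoryl group the ring ester need not lie in the enolate plane, which avoids the unfavourable enolendo geometry of a plain acetate enolate. The one new stereocentre, C7, is fixed by the tether (delivery cis to O8) and by the obligatory backside attack, C6 keeps its configuration, and both demands coincide with trans-diaxial opening of the half-chair that has the C5 isopropenyl and C10 vinyl groups equatorial. The step needs attack at C7 rather than C6 and C- rather than O-alkylation: attack at C6 would be a 6-endo closure to a bridged δ-lactone through the less favourable half-chair, and the carbonyl and phosphoryl oxygens are tied up in the sodium chelate, which leaves carbon as the free nucleophilic site. One equivalent of base suffices, the silyl ether and the two unactivated alkenes are inert, and the C6 alkoxide should not persist long enough to translactonise.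

**Step 18**
Reactants: 22 hydroxy lactone
Product: 23 6β-tert-butyldimethylsilyloxy-9α-triethylsilyloxy α-methylene lactone
Conditions: TBSOTf, 2,6-lutidine, CH2Cl2, 0 °C to rt
Reagents that add atoms: tert-butyldimethylsilyl triflate CC(C)(C)[Si](C)(C)OS(=O)(=O)C(F)(F)F
Why: Silyl triflate silylation of the hindered secondary alcohol masks O6 so that only O9 can be acylated in step 22.

**Step 19**
Reactants: 23 bis-silyl ether
Product: 25 enal (C5 side chain C(=CH2)CHO), via allylic alcohol 24 (not isolated)
Conditions: SeO2 (0.3 equiv), t-BuOOH, CH2Cl2, rt; crude product, MnO2, CH2Cl2, rt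
Reagents that add atoms: tert-butyl hydroperoxide CC(C)(C)OO
Why: Riley allylic oxidation (ene reaction, then [2,3]-shift) should occur at the methyl group of the only electron-rich alkene that has allylic hydrogens, as known for elemene-type isopropenyl groups, and MnO2 carries the primary allylic alcohol on to the enal.

**Step 20**
Reactants: 25 enal bis-silyl ether
Product: 26 9α-hydroxy-6β-TBS-oxy enal
Conditions: HF·pyridine, pyridine, THF, 0 °C
Reagents that add atoms: none
Why: Selective fluoride desilylation: a triethylsilyl ether is cleaved much faster than a tert-butyldimethylsilyl ether under buffered HF.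

**Step 21**
Reactants: 26 homoallylic alcohol
Product: 27 (1S)-1,2-epoxide (10α-oxiranyl) with free 9α-OH
Conditions: VO(acac)2 (10 mol %), t-BuOOH, toluene, rt to 40 °C
Reagents that add atoms: tert-butyl hydroperoxide CC(C)(C)OO
Why: Hydroxyl-directed epoxidation of a homoallylic alcohol: the vinyl group is the only alkene not deactivated by a carbonyl group, and the vanadium alkoxide on O9 reaches it in the rotamer whose C1=C2 bond points away from the C5 side chain, on the face turned toward O9, which in either chair form of the ring leads to the (1S) oxirane.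

**Step 22**
Reactants: 27 epoxy alcohol; 28 methacrylic anhydride
Product: 29 9α-methacrylate 6β-TBS ether
Conditions: DMAP, Et3N, CH2Cl2, rt
Reagents that add atoms: methacrylic anhydride (28) CC(=C)C(=O)OC(=O)C(C)=C
Why: DMAP-catalysed acyl transfer to the only free hydroxyl; O8 is locked in the lactone, so no acyl migration is possible.

**Step 23**
Reactants: 29 silyl ether
Product: 30 CNP0124638.3 (target)
Conditions: HF·pyridine, THF, 0 °C to rt
Reagents that add atoms: none
Why: Fluoride desilylation under mildly acidic conditions, which the Michael acceptors, the ester and the monosubstituted epoxide should tolerate, frees the 6β-hydroxyl without touching any stereocentre.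

**Compound list**
1 | benzoic acid | OC(=O)c1ccccc1 | starting material
2 | 1-methylcyclohexa-2,5-diene-1-carboxylic acid | CC1(C(=O)O)C=CCC=C1 | intermediate
3 | (1-methylcyclohexa-2,5-dien-1-yl)methanol | CC1(CO)C=CCC=C1 | intermediate
4 | TBDPS ether of 3 | CC1(CO[Si](c2ccccc2)(c2ccccc2)C(C)(C)C)C=CCC=C1 | intermediate
5 | 4-methyl-4-(TBDPS-oxymethyl)cyclohexa-2,5-dien-1-one | CC1(CO[Si](c2ccccc2)(c2ccccc2)C(C)(C)C)C=CC(=O)C=C1 | intermediate
6 | isopropenylboronic acid pinacol ester | CC(=C)B1OC(C)(C)C(C)(C)O1 | starting material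
7 | 5β-isopropenyl-10β-methyl-10α-(TBDPS-oxymethyl)cyclohex-8-en-7-one | C1=CC(=O)C[C@@H](C(C)=C)[C@]1(C)CO[Si](c2ccccc2)(c3ccccc3)C(C)(C)C | intermediate
8 | 8α,9α-epoxy ketone | [C@@H]12O[C@@H]1C(=O)C[C@@H](C(C)=C)[C@]2(C)CO[Si](c3ccccc3)(c4ccccc4)C(C)(C)C | intermediate
9 | 8α,9α-epoxy-7α-ol | [C@@H]12O[C@@H]1[C@H](O)C[C@@H](C(C)=C)[C@]2(C)CO[Si](c3ccccc3)(c4ccccc4)C(C)(C)C | intermediate
10 | 6-ene 8α,9α-epoxide, TBDPS ether | [C@@H]12O[C@@H]1C=C[C@@H](C(C)=C)[C@]2(C)CO[Si](c3ccccc3)(c4ccccc4)C(C)(C)C | intermediate
11 | 10α-hydroxymethyl vinyl epoxide | [C@@H]12O[C@@H]1C=C[C@@H](C(C)=C)[C@]2(C)CO | intermediate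
12 | 10α-formyl vinyl epoxide | [C@@H]12O[C@@H]1C=C[C@@H](C(C)=C)[C@]2(C)C=O | intermediate
13 | 10α-vinyl vinyl epoxide | [C@@H]12O[C@@H]1C=C[C@@H](C(C)=C)[C@]2(C)C=C | intermediate
14 | 8β-acetoxy-9α-ol | O[C@@H]1[C@@H](OC(C)=O)C=C[C@@H](C(C)=C)[C@]1(C)C=C | intermediate
15 | 8β-acetoxy-9α-OTES | CC[Si](CC)(CC)O[C@@H]1[C@@H](OC(C)=O)C=C[C@@H](C(C)=C)[C@]1(C)C=C | intermediate
16 | 8β-allylic alcohol, 9α-OTES | CC[Si](CC)(CC)O[C@@H]1[C@@H](O)C=C[C@@H](C(C)=C)[C@]1(C)C=C | intermediate
17 | 6β,7β-epoxy-8β-ol, 9α-OTES | CC[Si](CC)(CC)O[C@@H]1[C@@H](O)[C@H]2O[C@H]2[C@@H](C(C)=C)[C@]1(C)C=C | intermediate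
18 | diethylphosphonoacetic acid | OC(=O)CP(=O)(OCC)OCC | starting material
19 | 6β,7β-epoxy-8α-yl diethylphosphonoacetate, 9α-OTES (key-step precursor) | CC[Si](CC)(CC)O[C@@H]1[C@H](OC(=O)CP(=O)(OCC)OCC)[C@H]2O[C@H]2[C@@H](C(C)=C)[C@]1(C)C=C | intermediate
20 | formaldehyde (used as paraformaldehyde) | C=O | starting material
21 | α-(diethoxyphosphoryl) cis-γ-lactone, 6β-OH (in the flask as its C11 sodium carbanion, C11 not a fixed centre) | CC[Si](CC)(CC)O[C@@H]1[C@@H]2OC(=O)C(P(=O)(OCC)OCC)[C@@H]2[C@@H](O)[C@@H](C(C)=C)[C@]1(C)C=C | intermediate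
22 | 6β-hydroxy α-methylene lactone, 9α-OTES (key-step product) | CC[Si](CC)(CC)O[C@@H]1[C@@H]2OC(=O)C(=C)[C@@H]2[C@@H](O)[C@@H](C(C)=C)[C@]1(C)C=C | intermediate
23 | 6β-OTBS, 9α-OTES α-methylene lactone | CC[Si](CC)(CC)O[C@@H]1[C@@H]2OC(=O)C(=C)[C@@H]2[C@@H](O[Si](C)(C)C(C)(C)C)[C@@H](C(C)=C)[C@]1(C)C=C | intermediate
24 | C15 allylic alcohol | CC[Si](CC)(CC)O[C@@H]1[C@@H]2OC(=O)C(=C)[C@@H]2[C@@H](O[Si](C)(C)C(C)(C)C)[C@@H](C(=C)CO)[C@]1(C)C=C | intermediate
25 | enal, 6β-OTBS, 9α-OTES | CC[Si](CC)(CC)O[C@@H]1[C@@H]2OC(=O)C(=C)[C@@H]2[C@@H](O[Si](C)(C)C(C)(C)C)[C@@H](C(=C)C=O)[C@]1(C)C=C | intermediate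
26 | enal, 6β-OTBS, 9α-OH | O[C@@H]1[C@@H]2OC(=O)C(=C)[C@@H]2[C@@H](O[Si](C)(C)C(C)(C)C)[C@@H](C(=C)C=O)[C@]1(C)C=C | intermediate
27 | (1S)-oxirane, 6β-OTBS, 9α-OH | O[C@@H]1[C@@H]2OC(=O)C(=C)[C@@H]2[C@@H](O[Si](C)(C)C(C)(C)C)[C@@H](C(=C)C=O)[C@]1(C)[C@H]1CO1 | intermediate
28 | methacrylic anhydride | CC(=C)C(=O)OC(=O)C(C)=C | starting material
29 | 9α-methacrylate, 6β-OTBS | C=C(C)C(=O)O[C@@H]1[C@@H]2OC(=O)C(=C)[C@@H]2[C@@H](O[Si](C)(C)C(C)(C)C)[C@@H](C(=C)C=O)[C@]1(C)[C@H]1CO1 | intermediate
30 | CNP0124638.3 | C=C(C)C(=O)O[C@@H]1[C@@H]2OC(=O)C(=C)[C@@H]2[C@@H](O)[C@@H](C(=C)C=O)[C@]1(C)[C@H]1CO1 | target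

Total step count: 23. Longest linear sequence: 23 steps, fully linear from benzoic acid.

**Steps most likely to fail**

1. Step 17.
   - What may go wrong: the stabilised carbanion may alkylate slowly, because the ester must turn into its less stable s-cis form before C11 can reach C7. Ester cleavage followed by epoxide migration, closure through the carbonyl oxygen, or attack at C6 could then compete.
   - Fallback: an untethered lactone annulation by known chemistry, setting out from 19 and rejoining the route at 23.
   - Methanolysis (K2CO3, MeOH, 0 °C) removes the phosphonoacetate and gives the 6β,7β-epoxy-8α-ol F1.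
   - Dilithioacetate (AcOH, 2 LiN(i-Pr)2, DME, 55 °C) opens the epoxide trans-diaxially at C7 to the dihydroxy acid F2.
   - Carbodiimide lactonisation (EDC·HCl, DMAP, CH2Cl2) closes onto the cis-disposed O8 to give the lactone lacking C13, F3.
   - TBSOTf/2,6-lutidine gives its 6β-silyl ether F4.
   - LiN(i-Pr)2 followed by [Me2N=CH2]I gives the Mannich base F5. MeI then gives the methiodide F6, from which NaHCO3 eliminates the amine to deliver 23.

2. Step 16.
   - What may go wrong: formation and displacement of the oxyphosphonium ion may be sluggish. The 8β-oxygen lies syn-axial to the C10 methyl and the incoming carboxylate is gauche to the silyl ether, so the alcohol may return unchanged or be esterified with retention through an acyloxyphosphonium pathway.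
   - Fallback: separate activation from displacement, setting out from 17 and returning at 19.
   - Tf2O/pyridine (CH2Cl2, −20 °C) gives the 8β-triflate F7.
   - The bare carboxylate CsO2CCH2P(O)(OEt)2 (from 18 and Cs2CO3, with 18-crown-6, toluene, rt) then displaces the triflate with inversion.

3. Step 21.
   - What may go wrong: oxygen transfer to the monosubstituted, neopentyl-type alkene may be slow, facial selectivity at C1 may erode, and the aldehyde may oxidise gradually during long reaction times.
   - Fallback: replace substrate direction by catalyst-controlled sorting, setting out from 26 and returning at 27.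
   - Undirected epoxidation with dimethyldioxirane (acetone, 0 °C) should give 27 together with its (1R)-epimer F8.
   - Hydrolytic kinetic resolution follows, using the enantiomer of (salen)Co(OAc) that spares (S)-configured terminal epoxides (H2O, THF). It should convert only the epimer into the 1,2-diol F9, which chromatography removes from 27.

**Further compounds**
F1 | step 17 | 6β,7β-epoxy-8α-ol, 9α-OTES | CC[Si](CC)(CC)O[C@@H]1[C@H](O)[C@H]2O[C@H]2[C@@H](C(C)=C)[C@]1(C)C=C
F2 | step 17 | 7α-carboxymethyl-6β,8α-diol, 9α-OTES | CC[Si](CC)(CC)O[C@@H]1[C@H](O)[C@H](CC(=O)O)[C@@H](O)[C@@H](C(C)=C)[C@]1(C)C=C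
F3 | step 17 | cis-γ-lactone lacking C13, 6β-OH | CC[Si](CC)(CC)O[C@@H]1[C@@H]2OC(=O)C[C@@H]2[C@@H](O)[C@@H](C(C)=C)[C@]1(C)C=C
F4 | step 17 | cis-γ-lactone lacking C13, 6β-OTBS | CC[Si](CC)(CC)O[C@@H]1[C@@H]2OC(=O)C[C@@H]2[C@@H](O[Si](C)(C)C(C)(C)C)[C@@H](C(C)=C)[C@]1(C)C=C
F5 | step 17 | α-(dimethylaminomethyl) lactone | CC[Si](CC)(CC)O[C@@H]1[C@@H]2OC(=O)C(CN(C)C)[C@@H]2[C@@H](O[Si](C)(C)C(C)(C)C)[C@@H](C(C)=C)[C@]1(C)C=C
F6 | step 17 | methiodide of F5 | CC[Si](CC)(CC)O[C@@H]1[C@@H]2OC(=O)C(C[N+](C)(C)C)[C@@H]2[C@@H](O[Si](C)(C)C(C)(C)C)[C@@H](C(C)=C)[C@]1(C)C=C.[I-]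
F7 | step 16 | 6β,7β-epoxy-8β-yl triflate, 9α-OTES | CC[Si](CC)(CC)O[C@@H]1[C@@H](OS(=O)(=O)C(F)(F)F)[C@H]2O[C@H]2[C@@H](C(C)=C)[C@]1(C)C=C
F8 | step 21 | (1R)-epimer of 27 | O[C@@H]1[C@@H]2OC(=O)C(=C)[C@@H]2[C@@H](O[Si](C)(C)C(C)(C)C)[C@@H](C(=C)C=O)[C@]1(C)[C@@H]1CO1
F9 | step 21 | 1,2-diol from F8 | O[C@@H]1[C@@H]2OC(=O)C(=C)[C@@H]2[C@@H](O[Si](C)(C)C(C)(C)C)[C@@H](C(=C)C=O)[C@]1(C)[C@@H](O)CO
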